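At late times a flask like this asks where the last electrophile goes, so I started there when you wanted a quick number.

solid electrophile 0.051 M; free base 3.00 equiv; protonated nucleophile 0.800 equiv; time 40 h

    acid set free + free base ⇌ salt of the base (K1 = 24700 M⁻¹, k1 = 323 M⁻¹ h⁻¹)
    electrophile + nucleophile → acid set free + product (k2 = 4.35 M⁻¹ h⁻¹)
    2 electrophile → homo dimer (k3 = 1.04 M⁻¹ h⁻¹)
    solid electrophile ⇌ electrophile, rate k4*(cs4 - [electrophile]) while solid is left; crystals form when [electrophile] > cs4 (cs4 = 18 mM, k4 = 1.47 h⁻¹)
    nucleophile + acid set free ⇌ protonated nucleophile, settled at all times (K5 = 2900 M⁻¹)
    acid set free + free base ⇌ idle adduct, settled at all times (K6 = 9.82 M⁻¹)

- part of the solid electrophile that has reacted (what has only dissolved counts as not reacted) at 40 h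
- share of the unused nucleophile that is free and not bound as protonated nucleophile, at 40 h

- percentages count the solid electrophile that a species holds: one homo dimer counts as two
- acid set free is meant together with its idle adduct
- a doubled species enters its step squared and goes two at a time
- solid, in amounts per volume of the solution: solid electrophile
- at the start none of the solid electrophile is in solution
- what has only dissolved of solid electrophile counts as not reacted
- run time (flask): 40 h

I divided the rate at which the electrophile goes to product by the rate at which it goes to homo dimer, and time dropped out. What remained was the split (a selectivity factor): 2.09 times c(nucleophile) over c(electrophile). With both concentrations at their charges the split came to 1.67, a share to product of 62.6% at that ratio. While solid stands, though, dissolution feeds the electrophile up to 18 mM, which is less than the charge. With c(electrophile) at that level and nucleophile at its charge, the split came to 4.74, higher, and the product is bounded by the nucleophile charge, 0.800 equiv.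

Acid set free goes to the salt of the base rather than the idle adduct, because the equilibrium constant times c(free base) at the start is 3800 for the salt against 1.5 for the adduct. Taking the salt step at balance, I had protonated over free nucleophile as 0.117 times c(salt of the base) over c(free base). I counted the salt as the charged acid plus the acid each product sets free, setting aside the other forms of the acid. That estimate gave fr of 90.4% with product at the share above, and 88.2% with product equal to the nucleophile charge. The split has no clock, so for c I took a half-life of electrophile with nucleophile at its charge, 3.91 h, far shorter than the run but lengthening as nucleophile falls. I promised a high c and no digit.

The forecast said 91.2% and 89%, starting from “Excess base drains the acid into the salt”. The flask gave 91.1% and 88.9%, with product at 65.1%.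

This flask was not at rest at 40.0 h: electrophile stood at 8.92% and the split, 2.09 times c(nucleophile) over c(electrophile) then, was 3.1. By 400 h c reached >99.9%, with electrophile at 0.0166%. Product gained 7.5 percentage points to stand at 72.6%, more than the 1.4 points homo dimer gained, and free base fell from 52.2% to 49.4%.

For the flask with 0.013 M of solid electrophile, whose charge is below 18 mM, the equivalents are the same, so the split at the charges again came to 1.67. That flask gave product over homo dimer, each counted in electrophile, of 1.66, with c at 76.1%.

Its constants belong to no real substance.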